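The product we want is mono adduct. In the alpha flask its readings are falling while substrate falls ever more slowly, and we must decide what to do to that flask at 2.0 h.

in all of them: substrate 1.5 M
- alpha: coupling partner 1.1 equiv; temperature 0 °C; the very flask that is asked about, followed so far
- epsilon: coupling partner 1.1 equiv; temperature 6 °C; run made earlier
- flask: coupling partner 1.10 equiv; temperature 0 °C; time 2.0 h

| run | time / min | mono adduct / % | substrate / % |
|---|---|---|---|
| alpha | 10.0 | 17.6 | 68.6 |
| alpha | 20.0 | 17.3 | 53.9 |
| alpha | 30.0 | 18.9 | 49.5 |
| alpha | 40.0 | 16.0 | 45.2 |
| alpha | 50.0 | 14.9 | 43.8 |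
| alpha | 60.0 | 14.5 | 43.0 |
| alpha | 80.0 | 13.5 | 39.3 |
| epsilon | 10.0 | 23.6 | 55.0 |
| epsilon | 20.0 | 20.1 | 44.6 |
| epsilon | 30.0 | 15.9 | 39.9 |
| epsilon | 40.0 | 15.2 | 39.1 |
| epsilon | 50.0 | 17.2 | 37.9 |
| epsilon | 60.0 | 12.5 | 37.2 |
| epsilon | 80.0 | 14.5 | 34.7 |

(readings scatter by 1 percentage point)

- Thursday's: at 2.0 h raise the temperature by 25 K, then wait 4.0 h
- Tuesday's: change nothing and wait 4.0 h more
- Monday's: at 2.0 h add substrate, 50.0 % of the amount charged, then wait 4.0 h

- what is added takes up no volume worth counting
- a reading or a percentage of mono adduct counts all its forms, free or not

- mono adduct, in percent of the substrate first charged, at 2.0 h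
- the remedy with the largest gain of mono adduct, or "none" below 2 percentage points (Thursday's / Tuesday's / Monday's / none)
- mono adduct present, in percent of the substrate first charged, after Thursday's
- mono adduct present, in percent of the substrate first charged, after Monday's

1. We suppose that mono adduct takes a second coupling partner to give bis adduct. Each point of substrate gone then costs one point of partner, and each such point no longer present as mono adduct costs another.
2. Let S and M be the substrate and mono adduct readings, in percent of substrate charged. The last alpha reading gives 2.1 percentage points for the partner gap G: partner charged, less substrate gone counted double, plus M.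
3. S counts double, so one G scatters by 2.2 points. The alpha gap is within that of zero.
4. The epsilon run ends at −6.1 points, beyond twice the scatter. A negative gap means the count has used more partner than was charged, so some mono adduct is probably sitting in a form we do not read. A gap near zero therefore does not tell us how much partner is free.
5. Decision: in the alpha flask the last two readings of mono adduct are 14.5 %, then 13.5 %, so by this rough extrapolation we expect about 11.5 % at 2.0 h and do not wait. We try Thursday's, since heat is our test of whether an unread form gives material back.

The forecast, which differs from us on the level and the remedy, says 13 % now, 11.5 % after Thursday's, 13.5 % after Monday's and none as the remedy, holding that “neither waiting, heating nor extra substrate makes more mono adduct”.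

The flask gives 11.4 %. Thursday's brings 6.7 points, reaching 18.1 %; Tuesday's brings −1.5 points; Monday's brings −0.28 points, ending at 11.1 %.

    substrate + coupling partner → mono adduct (k = 0.0310 /M/min, Ea = 68.0 kJ/mol)
    coupling partner + mono adduct → bis adduct (k = 0.0790 /M/min, Ea = 45.0 kJ/mol)
    crystals ⇌ mono adduct, rate k3*(cs3 - [mono adduct]) while solid is left; crystals form when [mono adduct] > cs3 (solubility = 0.300 M, k = 0.180 /min)
    mono adduct ⇌ isomer of the product (K = 1.60, k = 0.0110 /min, Ea = 90.0 kJ/mol, ΔH = −30.0 kJ/mol)
    coupling partner ⇌ dormant form (K = 1.60, k = 0.00760 /min, Ea = 77.0 kJ/mol, ΔH = −55.0 kJ/mol)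
    (constants at 0 °C)

At 2.00 h the flask's gap is −1.3 points; the gap read earlier from the last alpha reading was 2.1 points, with its scatter of 2.2 points. It is a difference of two stores: free partner plus dormant form, 11.4 % of the substrate charged, against isomer of the product, 12.8 %. At 2.00 h free partner, the limiting reagent, stands at 1.46 % of its charge. The flask is not at rest: dormant form goes from 0.147 M at 2.00 h to 0.00302 M at 20.0 h, substrate goes from 38.6 % at 2.00 h to 32.2 % at 20.0 h, and mono adduct stands at 9.97 % at 20.0 h. Over that span the gap moves by −14 points.

In the later neighbour flask, the same flask read at 8.00 h, the stores give a gap of −13 points, which lies −15 points from the 2.1 points read in the alpha run. With substrate at 33.8 %, the gap's definition returns 9.90 % of mono adduct; the computed result is 9.90 %.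

The earlier runs and the new flask were computed with made-up constants; noise was put on by code.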